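**Plan**

- Retrosynthesis: the palmitate C–O bond at O6 is cut first, then C4–C5 (aldol), giving methyl ketone 12 and the four-carbon aldehyde 16 (C1–C4). The acetyl carbon of 12 (C6) is the ester carbon of bis-oxazole 10.
- In 10 the O1–C2 bond of ring A (the 2,4-disubstituted oxazole) and the O1–C2 bond of ring B (the 5-monosubstituted oxazole) are cut together. This works because C2/N3/C4/C5/O1 of ring A, the bridging CH2 and C5/O1/C4/N3/C2 of ring B correspond atom for atom to an N-formylglycine–malonyl–serine chain (7), in which each ring oxygen is a carbonyl oxygen lying 1,4 to an amide carbon.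
- Forward: N-formylglycine, Meldrum's acid and L-serine methyl ester give 7 (steps 1–3). Both oxazoles close in one flask (step 4, ring A expected first, ring B second). The ester becomes the methyl ketone (steps 5, 6). A boron aldol joins C5 to C4 (step 10). Silylation, C6 reduction, palmitoylation and acid deprotection finish the route (steps 11–14).
- Stereochemistry: C2 and C3 come from D-threonine (steps 7–9, retentive diazotisation). C4 comes from Felkin–Anh/Cornforth addition to the α-alkoxy aldehyde (3,4-anti). C6 comes from (S)-CBS reduction. The serine centre is consumed in ring A.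

Key step: step 4

Remark on the chemistry: chain atoms are numbered C1 (methyl) to C6 (acyloxy carbinol). Aldehyde 7 is drawn as the keto form but should exist largely as its enol, so the descriptor at its α-carbon is nominal. The descriptor of dioxolane C4 changes between 16, 18 and 19 only through CIP priorities, not through any change of configuration.

**Route**

Step 1
Reactants: 1 N-formylglycine; 2 Meldrum's acid
Product: 3 5-(2-formamido-1-hydroxyethylidene)-2,2-dimethyl-1,3-dioxane-4,6-dione
Conditions: DCC, DMAP, CH2Cl2, 0 °C to rt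
Reagents that add atoms: none
Why: Carbodiimide/DMAP C-acylation of Meldrum's acid by an N-acyl amino acid is a standard route to acyl Meldrum's acids; glycine has no stereocentre to lose and the product is stabilised as its enol.

Step 2
Reactants: 3 acyl Meldrum's acid; 4 L-serine methyl ester hydrochloride
Product: 6 methyl N-(4-formamido-3-oxobutanoyl)-L-serinate, via formamidoacetylketene 5 (not isolated)
Conditions: Et3N, MeCN, reflux
Reagents that add atoms: none
Why: Thermolysis of an acyl Meldrum's acid releases acetone and CO2 to give an acylketene, which the free amine of serine methyl ester should trap far faster than its hydroxyl or the formamide N–H can (acylketene aminolysis to a β-keto amide); the serine centre is untouched.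

Step 3
Reactants: 6 methyl N-(4-formamido-3-oxobutanoyl)-L-serinate
Product: 7 methyl (2S)-2-(4-formamido-3-oxobutanamido)-3-oxopropanoate
Conditions: Dess–Martin periodinane, CH2Cl2, 0 °C to rt; crude product used directly
Reagents that add atoms: none
Why: Dess–Martin oxidation of serine-derived β-hydroxy amides to the α-amido aldehydes is the usual first half of the two-stage oxazole synthesis; about one equivalent at low temperature should oxidise the primary alcohol much faster than the malonyl CH2.

Step 4
Reactants: 7 methyl (2S)-2-(4-formamido-3-oxobutanamido)-3-oxopropanoate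
Product: 10 methyl 2-(1,3-oxazol-5-ylmethyl)-1,3-oxazole-4-carboxylate, via isocyano keto amido aldehyde 8 (not isolated), via isocyano ketone oxazole ester 9 (not isolated)
Conditions: PPh3, I2, Et3N (excess of each), CH2Cl2, 0 °C to rt; 7 added to the preformed reagent
Reagents that add atoms: none
Why: Proposed new method: Ph3PI2/Et3N should first dehydrate the formamide to isocyanide 8 and turn the secondary amide into an O-phosphonium imidate; the enol oxygen of the formylacetate unit then adds to that imidoyl carbon with loss of Ph3PO (ring A, O1–C2 bond, 5-endo closure at a trigonal carbon, 5-endo-dig in the nitrilium limit), after which the Et3N-generated enolate of α-isocyano ketone 9 closes through oxygen on the isocyanide carbon (ring B, O1–C2 bond, 5-endo-dig) and a proton shift aromatises it. The closest known reactions are the Robinson–Gabriel-type cyclodehydration of α-acylamino aldehydes and ketones with PPh3/I2/Et3N, and formamide-to-isocyanide dehydration by the same reagent followed by Schöllkopf-type closure of α-isocyano ketone enolates to 5-substituted oxazoles; what is new is running both on one β-keto amide in one flask. No stereocentre is formed and the serine centre becomes sp2, so its lability in 7 is immaterial. The step needs chemoselectivity: each carbonyl oxygen must pair with the amide carbon 1,4 to it, the ketone must not be lost as a β-iodo enamide, and the formamide nitrogen must not attack the activated malonamide carbon. The substrate should secure this because only the two 1,4-pairs can reach five-membered transition states through oxygen, early conversion of the formamide to the isocyanide removes its nitrogen nucleophile, and the β-keto amide ketone sits mainly in the keto form and should react with Ph3PI2 more slowly than the two N–H amides and the enolised aldehyde; enolisation toward the bridging CH2 is unproductive but reversible.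

Step 5
Reactants: 10 methyl 2-(1,3-oxazol-5-ylmethyl)-1,3-oxazole-4-carboxylate
Product: 11 N-methoxy-N-methyl-2-(1,3-oxazol-5-ylmethyl)-1,3-oxazole-4-carboxamide
Conditions: MeNH(OMe)·HCl, AlMe3, CH2Cl2, 0 °C to rt; KNaC4H4O6 (aq)
Reagents that add atoms: N,O-dimethylhydroxylamine hydrochloride, CNOC.Cl
Why: Weinreb amidation of a methyl ester with the aluminium amide made from AlMe3 and the amine hydrochloride is standard and too weakly basic to touch the C2–H of ring B or the bridging CH2.

Step 6
Reactants: 11 Weinreb amide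
Product: 12 1-[2-(1,3-oxazol-5-ylmethyl)-1,3-oxazol-4-yl]ethan-1-one
Conditions: MeMgBr, THF, −78 to 0 °C; NH4Cl (aq)
Reagents that add atoms: methylmagnesium bromide, C[Mg]Br
Why: Grignard addition to a Weinreb amide stops at the chelated tetrahedral intermediate and gives the ketone on work-up; at low temperature addition should outrun deprotonation at the oxazole C2–H or the bridging CH2.

Step 7
Reactants: 13 D-threonine
Product: 14 (2R,3S)-2,3-dihydroxybutanoic acid
Conditions: NaNO2, H2SO4 (aq), 0 °C to rt
Reagents that add atoms: water, O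
Why: Diazotisation of an α-amino acid in aqueous acid gives the α-hydroxy acid with net retention (double inversion through carboxylate participation), so the (2R,3S) configuration of D-threonine is carried into the future C3 and C2.

Step 8
Reactants: 14 (2R,3S)-2,3-dihydroxybutanoic acid
Product: 15 methyl (4R,5S)-2,2,5-trimethyl-1,3-dioxolane-4-carboxylate
Conditions: Me2C(OMe)2, MeOH, TsOH (cat.), 50 °C
Reagents that add atoms: 2,2-dimethoxypropane, COC(C)(C)OC; methanol, CO
Why: Acid-catalysed Fischer esterification and acetalisation in one operation protects the syn-diol as the trans-dioxolane without touching either stereocentre.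

Step 9
Reactants: 15 methyl (4R,5S)-2,2,5-trimethyl-1,3-dioxolane-4-carboxylate
Product: 16 (4R,5S)-2,2,5-trimethyl-1,3-dioxolane-4-carbaldehyde
Conditions: iBu2AlH, CH2Cl2, −78 °C; KNaC4H4O6 (aq); used at once
Reagents that add atoms: none
Why: Partial reduction of an α-alkoxy ester with iBu2AlH at −78 °C stops at the aluminium hemiacetal and releases the aldehyde on work-up; immediate use avoids epimerisation at the α-carbon (C3).

Step 10
Reactants: 12 methyl ketone; 16 (4R,5S)-2,2,5-trimethyl-1,3-dioxolane-4-carbaldehyde
Product: 18 (3S)-3-hydroxy-1-[2-(1,3-oxazol-5-ylmethyl)-1,3-oxazol-4-yl]-3-[(4S,5S)-2,2,5-trimethyl-1,3-dioxolan-4-yl]propan-1-one, via dicyclohexylboron enolate 17 (not isolated)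
Conditions: (c-C6H11)2BCl, Et3N, Et2O, −78 to 0 °C; then 16, −78 to −20 °C; MeOH, pH 7 buffer, H2O2, 0 °C
Reagents that add atoms: none
Why: Soft enolisation with (c-C6H11)2BCl/Et3N should engage only the ketone, and the boron aldol (closed transition state) with the α-alkoxy aldehyde should follow the polar Felkin–Anh/Cornforth sense, both of which predict the 3,4-anti adduct and hence S at C4; the minor C4 epimer should be removable by chromatography.

Step 11
Reactants: 18 aldol adduct
Product: 19 (3S)-1-[2-(1,3-oxazol-5-ylmethyl)-1,3-oxazol-4-yl]-3-(triethylsilyloxy)-3-[(4R,5S)-2,2,5-trimethyl-1,3-dioxolan-4-yl]propan-1-one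
Conditions: TESCl, imidazole, DMF, 0 °C to rt
Reagents that add atoms: chlorotriethylsilane, CC[Si](Cl)(CC)CC
Why: Silylation of a secondary alcohol with TESCl/imidazole is standard and mild enough to avoid retro-aldol or β-elimination; it leaves the C4 oxygen masked so that C6 can later be the only free hydroxyl.

Step 12
Reactants: 19 silyloxy ketone
Product: 20 (1R,3S)-1-[2-(1,3-oxazol-5-ylmethyl)-1,3-oxazol-4-yl]-3-(triethylsilyloxy)-3-[(4R,5S)-2,2,5-trimethyl-1,3-dioxolan-4-yl]propan-1-ol
Conditions: (S)-2-methyl-CBS-oxazaborolidine (cat.), BH3·SMe2 (excess), THF, −20 °C; then MeOH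
Reagents that add atoms: none
Why: Corey–Bakshi–Shibata reduction with the (S)-oxazaborolidine should give the (R)-carbinol at C6 when the oxazolyl group acts as the large substituent and the CH2 chain as the small one, the same sense as acetophenone to (R)-1-phenylethanol, so C6 is set by the catalyst.

Step 13
Reactants: 20 alcohol; 21 palmitic acid
Product: 22 (1R,3S)-1-[2-(1,3-oxazol-5-ylmethyl)-1,3-oxazol-4-yl]-3-(triethylsilyloxy)-3-[(4R,5S)-2,2,5-trimethyl-1,3-dioxolan-4-yl]propyl hexadecanoate
Conditions: DCC, DMAP (cat.), CH2Cl2, rt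
Reagents that add atoms: none
Why: Steglich esterification acylates the only free hydroxyl with retention at C6.

Step 14
Reactants: 22 protected palmitate
Product: 23 (1R,3S,4R,5S)-3,4,5-trihydroxy-1-[2-(1,3-oxazol-5-ylmethyl)-1,3-oxazol-4-yl]hexyl hexadecanoate (CNP0240423.1)
Conditions: TFA/H2O (9:1), CH2Cl2, 0 °C
Reagents that add atoms: none
Why: Acid hydrolysis removes the triethylsilyl ether and the isopropylidene acetal in one operation, while the palmitate is stable and acyl migration from O6 to O4 should be slow under cold acidic conditions.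

**Compound list**

1 | N-formylglycine | O=CNCC(=O)O | starting material
2 | Meldrum's acid (2,2-dimethyl-1,3-dioxane-4,6-dione) | CC1(C)OC(=O)CC(=O)O1 | starting material
3 | 5-(2-formamido-1-hydroxyethylidene)-2,2-dimethyl-1,3-dioxane-4,6-dione | O=CNCC(O)=C1C(=O)OC(C)(C)OC1=O | intermediate
4 | L-serine methyl ester hydrochloride | COC(=O)[C@@H](N)CO.Cl | starting material
5 | formamidoacetylketene, N-(2,4-dioxobut-3-en-1-yl)formamide (formed in the flask in step 2) | O=CNCC(=O)C=C=O | intermediate
6 | methyl N-(4-formamido-3-oxobutanoyl)-L-serinate | O=CNCC(=O)CC(=O)N[C@@H](CO)C(=O)OC | intermediate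
7 | methyl (2S)-2-(4-formamido-3-oxobutanamido)-3-oxopropanoate | O=CNCC(=O)CC(=O)N[C@@H](C=O)C(=O)OC | intermediate
8 | methyl (2S)-2-(4-isocyano-3-oxobutanamido)-3-oxopropanoate (formed in the flask in step 4) | [C-]#[N+]CC(=O)CC(=O)N[C@@H](C=O)C(=O)OC | intermediate
9 | methyl 2-(3-isocyano-2-oxopropyl)-1,3-oxazole-4-carboxylate (formed in the flask in step 4) | [C-]#[N+]CC(=O)Cc1nc(C(=O)OC)co1 | intermediate
10 | methyl 2-(1,3-oxazol-5-ylmethyl)-1,3-oxazole-4-carboxylate | COC(=O)c1coc(Cc2cnco2)n1 | intermediate
11 | N-methoxy-N-methyl-2-(1,3-oxazol-5-ylmethyl)-1,3-oxazole-4-carboxamide | CON(C)C(=O)c1coc(Cc2cnco2)n1 | intermediate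
12 | 1-[2-(1,3-oxazol-5-ylmethyl)-1,3-oxazol-4-yl]ethan-1-one | CC(=O)c1coc(Cc2cnco2)n1 | intermediate
13 | D-threonine, (2R,3S)-2-amino-3-hydroxybutanoic acid | C[C@H](O)[C@@H](N)C(=O)O | starting material
14 | (2R,3S)-2,3-dihydroxybutanoic acid | C[C@H](O)[C@@H](O)C(=O)O | intermediate
15 | methyl (4R,5S)-2,2,5-trimethyl-1,3-dioxolane-4-carboxylate | COC(=O)[C@@H]1OC(C)(C)O[C@H]1C | intermediate
16 | (4R,5S)-2,2,5-trimethyl-1,3-dioxolane-4-carbaldehyde | O=C[C@@H]1OC(C)(C)O[C@H]1C | intermediate
17 | dicyclohexyl{1-[2-(1,3-oxazol-5-ylmethyl)-1,3-oxazol-4-yl]ethenyloxy}borane (boron enolate, formed in the flask in step 10) | C=C(OB(C1CCCCC1)C1CCCCC1)c1coc(Cc2cnco2)n1 | intermediate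
18 | (3S)-3-hydroxy-1-[2-(1,3-oxazol-5-ylmethyl)-1,3-oxazol-4-yl]-3-[(4S,5S)-2,2,5-trimethyl-1,3-dioxolan-4-yl]propan-1-one | O=C(C[C@H](O)[C@@H]1OC(C)(C)O[C@H]1C)c1coc(Cc2cnco2)n1 | intermediate
19 | (3S)-1-[2-(1,3-oxazol-5-ylmethyl)-1,3-oxazol-4-yl]-3-(triethylsilyloxy)-3-[(4R,5S)-2,2,5-trimethyl-1,3-dioxolan-4-yl]propan-1-one | O=C(C[C@H](O[Si](CC)(CC)CC)[C@@H]1OC(C)(C)O[C@H]1C)c1coc(Cc2cnco2)n1 | intermediate
20 | (1R,3S)-1-[2-(1,3-oxazol-5-ylmethyl)-1,3-oxazol-4-yl]-3-(triethylsilyloxy)-3-[(4R,5S)-2,2,5-trimethyl-1,3-dioxolan-4-yl]propan-1-ol | O[C@H](C[C@H](O[Si](CC)(CC)CC)[C@@H]1OC(C)(C)O[C@H]1C)c1coc(Cc2cnco2)n1 | intermediate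
21 | palmitic acid (hexadecanoic acid) | CCCCCCCCCCCCCCCC(=O)O | starting material
22 | (1R,3S)-1-[2-(1,3-oxazol-5-ylmethyl)-1,3-oxazol-4-yl]-3-(triethylsilyloxy)-3-[(4R,5S)-2,2,5-trimethyl-1,3-dioxolan-4-yl]propyl hexadecanoate | CCCCCCCCCCCCCCCC(=O)O[C@H](C[C@H](O[Si](CC)(CC)CC)[C@@H]1OC(C)(C)O[C@H]1C)c1coc(Cc2cnco2)n1 | intermediate
23 | (1R,3S,4R,5S)-3,4,5-trihydroxy-1-[2-(1,3-oxazol-5-ylmethyl)-1,3-oxazol-4-yl]hexyl hexadecanoate | CCCCCCCCCCCCCCCC(=O)O[C@H](C[C@H](O)[C@H](O)[C@H](C)O)c1coc(Cc2cnco2)n1 | target

**Step count**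

Total: 14 steps. Longest linear sequence: 11 steps (steps 1–6 and 10–14); steps 7–9 form the side branch to aldehyde 16.

**Steps most likely to fail**

1. Step 4 (Proposed new method). The phosphonium reagent may iodinate the enol of the β-keto amide, or the isocyanide may oligomerise before ring B closes, so that only one ring or neither forms. The fallback closes the rings one after the other by known reactions; it sets out from 3 and comes back at 10. Compound 3 is heated in MeOH to give, through ketene 5, methyl 4-formamido-3-oxobutanoate F1. Dehydration of its formamide with POCl3/Et3N (CH2Cl2, −30 °C) gives methyl 4-isocyano-3-oxobutanoate F2, which should close under the same base (Schöllkopf-type) to methyl 2-(1,3-oxazol-5-yl)acetate F3. LiOH (THF/H2O, 0 °C) gives 2-(1,3-oxazol-5-yl)acetic acid F4. Carbodiimide coupling (EDC·HCl, HOBt, iPr2NEt, CH2Cl2) with 4 gives methyl N-[2-(1,3-oxazol-5-yl)acetyl]-L-serinate F5. Dess–Martin oxidation gives methyl (2S)-2-[2-(1,3-oxazol-5-yl)acetamido]-3-oxopropanoate F6, and the documented single cyclodehydration with PPh3/I2/Et3N closes ring A to 10.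

2. Step 10. Facial selectivity in the addition to the α-alkoxy aldehyde may be poor, or the oxazole nitrogens may sequester the boron reagent so that enolisation stalls. The fallback replaces the aldol by a nitrile oxide cycloaddition, which forms C5–C6 and O–C4 instead of C4–C5 and needs no Lewis acid; it sets out from 10 and 16 and comes back at 18. Reduction of 10 with iBu2AlH (CH2Cl2, −78 °C) gives 2-(1,3-oxazol-5-ylmethyl)-1,3-oxazole-4-carbaldehyde F7, and NH2OH·HCl/pyridine gives its (E)-oxime F8. Wittig methylenation of 16 (Ph3P=CH2, THF, −78 to 0 °C) gives (4S,5S)-4-ethenyl-2,2,5-trimethyl-1,3-dioxolane F9. Oxidation of F8 with PhI(OAc)2 in MeOH in the presence of F9 generates 2-(1,3-oxazol-5-ylmethyl)-1,3-oxazole-4-carbonitrile oxide F10. This should add to the alkene anti to the allylic oxygen (inside-alkoxy effect) to give (5S)-3-[2-(1,3-oxazol-5-ylmethyl)-1,3-oxazol-4-yl]-5-[(4R,5S)-2,2,5-trimethyl-1,3-dioxolan-4-yl]-4,5-dihydro-1,2-oxazole F11, with diastereomers separable at this stage. Reductive N–O cleavage and imine hydrolysis (Raney Ni, H2, B(OH)3, MeOH/H2O) then gives 18.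

3. Step 12. Facial selectivity may be eroded because borane can coordinate to N3 of ring A next to the carbonyl and open an uncatalysed pathway. The fallback makes the reduction stereoconvergent instead of selective; it sets out from 19 and comes back at 20 and 22. NaBH4 (MeOH, −40 °C) should give 20 together with its C6 epimer, (1S,3S)-1-[2-(1,3-oxazol-5-ylmethyl)-1,3-oxazol-4-yl]-3-(triethylsilyloxy)-3-[(4R,5S)-2,2,5-trimethyl-1,3-dioxolan-4-yl]propan-1-ol F12. After separation, 20 continues through step 13. F12 is esterified with inversion by a Mitsunobu reaction with palmitic acid 21 (PPh3, DIAD, THF, 0 °C) and so gives 22 directly.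

**Further compounds**

F1 | step 4 | methyl 4-formamido-3-oxobutanoate | O=CNCC(=O)CC(=O)OC
F2 | step 4 | methyl 4-isocyano-3-oxobutanoate | [C-]#[N+]CC(=O)CC(=O)OC
F3 | step 4 | methyl 2-(1,3-oxazol-5-yl)acetate | COC(=O)Cc1cnco1
F4 | step 4 | 2-(1,3-oxazol-5-yl)acetic acid | OC(=O)Cc1cnco1
F5 | step 4 | methyl N-[2-(1,3-oxazol-5-yl)acetyl]-L-serinate | COC(=O)[C@H](CO)NC(=O)Cc1cnco1
F6 | step 4 | methyl (2S)-2-[2-(1,3-oxazol-5-yl)acetamido]-3-oxopropanoate | COC(=O)[C@H](C=O)NC(=O)Cc1cnco1
F7 | step 10 | 2-(1,3-oxazol-5-ylmethyl)-1,3-oxazole-4-carbaldehyde | O=Cc1coc(Cc2cnco2)n1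
F8 | step 10 | (E)-2-(1,3-oxazol-5-ylmethyl)-1,3-oxazole-4-carbaldehyde oxime | O/N=C/c1coc(Cc2cnco2)n1
F9 | step 10 | (4S,5S)-4-ethenyl-2,2,5-trimethyl-1,3-dioxolane | C=C[C@@H]1OC(C)(C)O[C@H]1C
F10 | step 10 | 2-(1,3-oxazol-5-ylmethyl)-1,3-oxazole-4-carbonitrile oxide | [O-][N+]#Cc1coc(Cc2cnco2)n1
F11 | step 10 | (5S)-3-[2-(1,3-oxazol-5-ylmethyl)-1,3-oxazol-4-yl]-5-[(4R,5S)-2,2,5-trimethyl-1,3-dioxolan-4-yl]-4,5-dihydro-1,2-oxazole | O1N=C(c2coc(Cc3cnco3)n2)C[C@H]1[C@@H]4OC(C)(C)O[C@H]4C
F12 | step 12 | (1S,3S)-1-[2-(1,3-oxazol-5-ylmethyl)-1,3-oxazol-4-yl]-3-(triethylsilyloxy)-3-[(4R,5S)-2,2,5-trimethyl-1,3-dioxolan-4-yl]propan-1-ol | O[C@@H](C[C@H](O[Si](CC)(CC)CC)[C@@H]1OC(C)(C)O[C@H]1C)c1coc(Cc2cnco2)n1
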